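**Retrosynthetic overview**
- Numbering of the bicyclo[4.2.0]octane core: C1 ring-fusion C(Me), C2 CH-O, C3 =C(Me), C4 =CH, C5 C(Me)-O, C6 ring-fusion CH, C7 C(Me)(pyrone), C8 CH(Me).
- Last rings: the O-O bridge over C2 and C5 comes from [4+2] addition of singlet oxygen to the bicyclic diene, on the face anti to the cyclobutane.
- Enabling feature: the cyclobutane (C1, C6, C7, C8) cis-fused to the six-membered carbocycle (C1 to C6) is the closed valence tautomer of an all-cis cycloocta-1,3,5-triene whose only sp3 atoms are C7 and C8. In that tautomer C1-C2 is an ordinary ring olefin, so relay ring-closing metathesis of an open-chain pentaene makes C1=C2 (eight-membered ring), and disrotatory 6π closure then makes C1-C6 (four- and six-membered rings) in the same flask.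
- The pentaene comes from Negishi coupling (C4-C5) of a Z-vinyl iodide with a Z-dienylzinc. The vinyl iodide comes from an α-quaternary aldehyde by Stork-Zhao olefination (C5=C6).
- C7 and C8 are set together in a chair Claisen rearrangement, with chirality transfer from an (S)-allylic alcohol whose pentenyl chain later serves as the metathesis relay. The pyrone (first ring) comes from a triketide.

Key step: step 14

Remark: the β-keto ester, the triketide, the pyronyl propanal and the unresolved allylic alcohol are racemates or mixtures of labile stereoisomers and tautomers, so their SMILES carry no descriptors at those centres.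

Step 1
Reactants: 1 ethyl 2-methyl-3-oxopentanoate; 2 N-methoxy-N-methylpropanamide
Product: 3 ethyl 2,4-dimethyl-3,5-dioxoheptanoate
Conditions: LDA (2.3 equiv), THF, -78 to 0 °C; 2, -78 to 0 °C; then 1 M HCl
Reagents that add atoms: none
Why: The β-keto ester dianion is acylated at its more reactive γ-carbon (Claisen-type dianion C-acylation), and the stable tetrahedral adduct of the Weinreb amide prevents proton transfer and over-addition, with no lasting stereocentre formed.

Step 2
Reactants: 3 ethyl 2,4-dimethyl-3,5-dioxoheptanoate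
Product: 4 6-ethyl-4-hydroxy-3,5-dimethyl-2H-pyran-2-one
Conditions: DBU (1.5 equiv), toluene, 80 °C
Reagents that add atoms: none
Why: Base-mediated lactonisation of the δ-enol onto the ester (triketide to 4-hydroxy-2-pyrone cyclisation) is driven by formation of the conjugated pyrone and erases both labile stereocentres.

Step 3
Reactants: 4 6-ethyl-4-hydroxy-3,5-dimethyl-2H-pyran-2-one
Product: 5 2-ethyl-6-methoxy-3,5-dimethyl-4H-pyran-4-one
Conditions: MeOTf (1.1 equiv), CH2Cl2, 0 °C to rt; then sat. aq. NaHCO3
Reagents that add atoms: methyl trifluoromethanesulfonate COS(=O)(=O)C(F)(F)F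
Why: Without base the hard alkylating agent methylates the lactone carbonyl oxygen to a 4-hydroxy-2-methoxypyrylium salt, whose deprotonation gives the α-methoxy-γ-pyrone rather than the 4-methoxy-α-pyrone (regioselective O-alkylation of a 4-hydroxy-2-pyrone).

Step 4
Reactants: 5 2-ethyl-6-methoxy-3,5-dimethyl-4H-pyran-4-one
Product: 6 2-(6-methoxy-3,5-dimethyl-4-oxo-4H-pyran-2-yl)propanal
Conditions: LiHMDS (2.2 equiv), THF, -78 °C; HCO2Et, -78 to -20 °C; then 1 M HCl
Reagents that add atoms: ethyl formate CCOC=O
Why: The CH2 of the 2-ethyl group is the vinylogous α-position of the pyrone, so its lithium dienolate undergoes Claisen-type C-formylation, driven by deprotonation of the more acidic product.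

Step 5
Reactants: 7 5-bromopent-1-ene; 8 (E)-2-methylbut-2-enal
Product: 10 (2E)-3-methylnona-2,8-dien-4-ol (racemic), via pent-4-enylmagnesium bromide 9 (not isolated)
Conditions: Mg, THF, rt; 8, 0 °C; then sat. aq. NH4Cl
Reagents that add atoms: none
Why: Grignard 1,2-addition to the enal gives the secondary allylic alcohol as a racemate with the E-olefin untouched.

Step 6
Reactants: 10 (2E)-3-methylnona-2,8-dien-4-ol (racemic)
Product: 11 (2E,4S)-3-methylnona-2,8-dien-4-ol
Conditions: Ti(OiPr)4 (0.15 equiv), D-(-)-diisopropyl tartrate (0.18 equiv), t-BuOOH (0.6 equiv), 4 Å MS, CH2Cl2, -20 °C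
Reagents that add atoms: none
Why: In the Sharpless kinetic resolution with the D-(-)-tartrate the (R)-alcohol is epoxidised much faster, so the (S)-alcohol is left behind, and the isolated terminal vinyl group is inert.

Step 7
Reactants: 6 2-(6-methoxy-3,5-dimethyl-4-oxo-4H-pyran-2-yl)propanal; 11 (2E,4S)-3-methylnona-2,8-dien-4-ol
Product: 12 2-methoxy-3,5-dimethyl-6-[(1E)-1-{[(2E,4S)-3-methylnona-2,8-dien-4-yl]oxy}prop-1-en-2-yl]-4H-pyran-4-one
Conditions: PPTS (0.1 equiv), benzene, reflux, Dean-Stark trap with 4 Å MS
Reagents that add atoms: none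
Why: Acid-catalysed dehydrative enol etherification (hemiacetal, oxocarbenium ion, loss of the pyrone-acidified α-proton) leaves the carbinol C-O bond intact, and under equilibrating conditions A1,3 strain places H rather than OR cis to the conjugated pyrone, which gives the E-enol ether.

Step 8
Reactants: 12 the allyl vinyl ether of step 7
Product: 13 (2R,3R,4E)-2-(6-methoxy-3,5-dimethyl-4-oxo-4H-pyran-2-yl)-2,3,4-trimethyldeca-4,9-dienal
Conditions: toluene, base-washed sealed tube, 130 °C
Reagents that add atoms: none
Why: The Claisen rearrangement runs through the chair transition state with the pyrone and the pentenyl chain equatorial, so the E-enol ether and the E-olefin fix the C7/C8 relative configuration, the (S)-carbinol centre is transferred suprafacially into the absolute configuration, and the new olefin at C1 is E.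

Step 9
Reactants: 13 the aldehyde of step 8
Product: 14 2-[(2Z,4S,5R,6E)-2-iodo-4,5,6-trimethyldodeca-2,6,11-trien-4-yl]-6-methoxy-3,5-dimethyl-4H-pyran-4-one
Conditions: EtPPh3I, n-BuLi, THF, rt; [I][I] (iodine), -78 °C; NaHMDS, -20 °C; 13, -78 to -20 °C
Reagents that add atoms: ethyltriphenylphosphonium iodide CC[P+](c1ccccc1)(c1ccccc1)c1ccccc1.[I-]; iodine [I][I]
Why: Stork-Zhao olefination with (1-iodoethylidene)triphenylphosphorane proceeds through the kinetic cis-oxaphosphetane and puts iodine cis to C7 (Z), and the non-enolisable aldehyde cannot epimerise.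

Step 10
Reactants: 15 prop-2-yn-1-ol
Product: 17 (2Z)-3-iodo-2-methylprop-2-en-1-ol, via oxamagnesacycle 16 (not isolated)
Conditions: MeMgBr (2.5 equiv), CuI (0.1 equiv), Et2O/THF, -10 °C to rt; iodine, 0 °C; then sat. aq. NH4Cl
Reagents that add atoms: methylmagnesium bromide C[Mg]Br; iodine [I][I]
Why: Alkoxide-directed copper-catalysed anti-carbomagnesiation gives the chelated alkenylmagnesium species, and iodinolysis with retention places iodine cis to CH2OH.

Step 11
Reactants: 17 (2Z)-3-iodo-2-methylprop-2-en-1-ol
Product: 18 (2Z)-3-iodo-2-methylprop-2-enal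
Conditions: MnO2 (excess), CH2Cl2, rt, dark
Reagents that add atoms: none
Why: Neutral allylic oxidation with MnO2 keeps the Z-geometry and the vinyl iodide.

Step 12
Reactants: 18 (2Z)-3-iodo-2-methylprop-2-enal
Product: 19 (1Z)-1-iodo-2-methylbuta-1,3-diene
Conditions: Ph3PCH3Br, KOtBu, Et2O, 0 °C; 18, 0 °C; product kept as a cold ether solution
Reagents that add atoms: methyltriphenylphosphonium bromide C[P+](c1ccccc1)(c1ccccc1)c1ccccc1.[Br-]
Why: Wittig methylenation converts the aldehyde into the terminal vinyl group (the later C2 end) without touching the trisubstituted Z-olefin.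

Step 13
Reactants: 14 the Z-vinyl iodide of step 9; 19 (1Z)-1-iodo-2-methylbuta-1,3-diene
Product: 22 2-methoxy-3,5-dimethyl-6-[(3Z,5Z,7R,8R,9E)-3,5,7,8,9-pentamethylpentadeca-1,3,5,9,14-pentaen-7-yl]-4H-pyran-4-one, via dienyllithium 20 (not isolated), via dienylzinc bromide 21 (not isolated)
Conditions: 19, t-BuLi (2.0 equiv), Et2O, -78 °C; ZnBr2, THF, -78 to 0 °C; 14, Pd(PPh3)4 (5 mol%), THF, rt
Reagents that add atoms: none
Why: Negishi alkenyl-alkenyl coupling at zerovalent palladium forms C4-C5 with retention at both sp2 carbons, and the mild zinc reagent tolerates the pyrone while being reactive enough for the hindered iodide.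

Step 14
Reactants: 22 the open-chain pentaene of step 13
Product: 24 2-methoxy-3,5-dimethyl-6-[(1R,6R,7S,8R)-1,3,5,7,8-pentamethylbicyclo[4.2.0]octa-2,4-dien-7-yl]-4H-pyran-4-one, via cyclooctatriene 23 (not isolated)
Conditions: second-generation Hoveyda-Grubbs catalyst RuCl2(SIMes)(=CH-C6H4-2-OiPr) (10 mol%, two portions), CH2Cl2 (1 mM), 40 °C, argon sparge; held at 40 °C until 23 is consumed
Reagents that add atoms: none
Why: Proposed new method: ruthenium enters at the unhindered terminal vinyl of the pentenyl chain, expels cyclopentene and is thereby relayed onto C1, and metathesis of this alkylidene with the C2 vinyl group (or, after capture of ethylene, of the C2 alkylidene with the resulting isopropenyl group) closes the eight-membered ring at C1=C2, after which the all-cis triene 23 undergoes thermal disrotatory 6π electrocyclisation that bonds C1 to C6 across the ring. The closest known reaction types are relay ring-closing metathesis to trisubstituted medium-ring olefins, ene-diene ring-closing metathesis and the cyclooctatriene to bicyclo[4.2.0]octadiene half of 8π/6π cascades, and their coupling on a triene of this kind is the new element. The eight-membered ring closes by [2+2]/retro-[2+2] metathesis, helped by the two Z-olefins and the quaternary C7 that fold the chain, and the four- and six-membered rings close together in the transannular 6π event, which also withdraws 23 from the metathesis equilibrium. C1 and C6 are formed cis to each other by the disrotatory rule, and their sense relative to C7 and C8 is fixed by the tub conformer of 23 that closes, the one leading to 24 keeping both methyl groups of C7 and C8 on the convex face and only the flat pyrone and H-8 under the new diene. The step needs site selectivity for the terminal C2 vinyl over the internal olefins (attack there would contract the ring), which the methyl groups on C3 and C5 secure, and retention at C7 and C8, which is secure because neither centre is touched and 40 °C is too low for ring opening of 23 to an achiral tetraene.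

Step 15
Reactants: 24 the bicyclo[4.2.0]octadiene of step 14
Product: 25 target endoperoxide, (1R,2R,5S,6R,7S,8R) in the numbering of the overview
Conditions: O2, tetraphenylporphyrin (1 mol%), visible light, CH2Cl2, 0 °C
Reagents that add atoms: dioxygen O=O
Why: [4+2] cycloaddition of singlet oxygen to the s-cis cyclohexadiene takes place on the face anti to the cyclobutane (the face of the C1 methyl and H-6), which sets C2 and C5 in one event, while the electron-poor pyrone is inert.

**Compound list**
1 | ethyl 2-methyl-3-oxopentanoate | CCOC(=O)C(C)C(=O)CC | starting material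
2 | N-methoxy-N-methylpropanamide | CCC(=O)N(C)OC | starting material
3 | ethyl 2,4-dimethyl-3,5-dioxoheptanoate | CCOC(=O)C(C)C(=O)C(C)C(=O)CC | intermediate
4 | 6-ethyl-4-hydroxy-3,5-dimethyl-2H-pyran-2-one | CCc1oc(=O)c(C)c(O)c1C | intermediate
5 | 2-ethyl-6-methoxy-3,5-dimethyl-4H-pyran-4-one | CCc1oc(OC)c(C)c(=O)c1C | intermediate
6 | 2-(6-methoxy-3,5-dimethyl-4-oxo-4H-pyran-2-yl)propanal | CC(C=O)c1oc(OC)c(C)c(=O)c1C | intermediate
7 | 5-bromopent-1-ene | C=CCCCBr | starting material
8 | (E)-2-methylbut-2-enal | C/C=C(C)/C=O | starting material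
9 | pent-4-en-1-ylmagnesium bromide | C=CCCC[Mg]Br | intermediate
10 | (2E)-3-methylnona-2,8-dien-4-ol, racemic | C/C=C(C)/C(O)CCCC=C | intermediate
11 | (2E,4S)-3-methylnona-2,8-dien-4-ol | C/C=C(C)/[C@@H](O)CCCC=C | intermediate
12 | 2-methoxy-3,5-dimethyl-6-[(1E)-1-{[(2E,4S)-3-methylnona-2,8-dien-4-yl]oxy}prop-1-en-2-yl]-4H-pyran-4-one | COc1oc(/C(C)=C/O[C@@H](CCCC=C)/C(C)=C/C)c(C)c(=O)c1C | intermediate
13 | (2R,3R,4E)-2-(6-methoxy-3,5-dimethyl-4-oxo-4H-pyran-2-yl)-2,3,4-trimethyldeca-4,9-dienal | COc1oc([C@@](C=O)(C)[C@H](C)/C(C)=C/CCCC=C)c(C)c(=O)c1C | intermediate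
14 | 2-[(2Z,4S,5R,6E)-2-iodo-4,5,6-trimethyldodeca-2,6,11-trien-4-yl]-6-methoxy-3,5-dimethyl-4H-pyran-4-one | COc1oc([C@@](/C=C(/C)I)(C)[C@H](C)/C(C)=C/CCCC=C)c(C)c(=O)c1C | intermediate
15 | prop-2-yn-1-ol | C#CCO | starting material
16 | 4-methyl-2,5-dihydro-1,2-oxamagnesole (chelated Z-alkenylmagnesium alkoxide) | CC1=C[Mg]OC1 | intermediate
17 | (2Z)-3-iodo-2-methylprop-2-en-1-ol | I/C=C(/C)CO | intermediate
18 | (2Z)-3-iodo-2-methylprop-2-enal | I/C=C(/C)C=O | intermediate
19 | (1Z)-1-iodo-2-methylbuta-1,3-diene | I/C=C(/C)C=C | intermediate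
20 | (1Z)-2-methylbuta-1,3-dien-1-yllithium | [Li]/C=C(/C)C=C | intermediate
21 | bromo[(1Z)-2-methylbuta-1,3-dien-1-yl]zinc | Br[Zn]/C=C(/C)C=C | intermediate
22 | 2-methoxy-3,5-dimethyl-6-[(3Z,5Z,7R,8R,9E)-3,5,7,8,9-pentamethylpentadeca-1,3,5,9,14-pentaen-7-yl]-4H-pyran-4-one | COc1oc([C@@](/C=C(/C)\C=C(\C)C=C)(C)[C@H](C)/C(C)=C/CCCC=C)c(C)c(=O)c1C | intermediate
23 | 2-methoxy-3,5-dimethyl-6-[(1R,8R,2Z,4Z,6Z)-1,3,5,7,8-pentamethylcycloocta-2,4,6-trien-1-yl]-4H-pyran-4-one | COc1oc([C@]2(C)/C=C(C)\C=C(C)/C=C(C)\[C@H]2C)c(C)c(=O)c1C | intermediate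
24 | 2-methoxy-3,5-dimethyl-6-[(1R,6R,7S,8R)-1,3,5,7,8-pentamethylbicyclo[4.2.0]octa-2,4-dien-7-yl]-4H-pyran-4-one | COc1oc([C@@]2(C)[C@H](C)[C@@]3(C)C=C(C)C=C(C)[C@@H]23)c(C)c(=O)c1C | intermediate
25 | target: 2,5-epidioxy adduct of 24, O-O bridge anti to the cyclobutane, (1R,2R,5S,6R,7S,8R) | COc1oc([C@@]2(C)[C@H](C)[C@@]3(C)[C@@H]4OO[C@@](C)(C=C4C)[C@@H]23)c(C)c(=O)c1C | target

Total step count: 15.
Longest linear sequence: 10 steps (steps 1 to 4, 7 to 9, 13 to 15).

**Steps most likely to fail**

1. Step 14 (labelled).
 - What may go wrong: ruthenium may not be handed over to, or may not react at, the hindered olefin at C1. The internal olefins of the triene may be attacked instead, with ring contraction. The two tub conformers may close with poor facial selectivity; in that case the separated unwanted valence isomer can be returned to the equilibrium through 23 by gentle warming.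
 - Fallback: it sets out from 14 and comes back at 24, and it joins the same two carbons by known carbonyl chemistry.
 - Lemieux-Johnson cleavage (OsO4 cat., NaIO4, 2,6-lutidine, dioxane/H2O) of the two non-halogenated olefins of 14 should give the keto vinyl iodide F1.
 - Iodo alcohol 17 is turned (t-BuLi, 3 equiv, Et2O, -78 °C; Bu3SnCl) into the Z-stannyl alcohol F2.
 - Stille coupling of the two (Pd(PPh3)4, copper thiophene-2-carboxylate Cu(O2C-C4H3S), DMF, rt) gives the keto dienol F3, and MnO2 gives the keto dienal F4.
 - Intramolecular McMurry coupling (TiCl3(DME)1.5, Zn-Cu couple, DME, reflux, slow addition), a known route from keto aldehydes to eight-membered cycloalkenes, then forms C1=C2 to give 23, which closes to 24.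

2. Step 9.
 - What may go wrong: the bulky, thermally fragile iodo ylide may add too slowly to the neopentyl-type aldehyde, with decay of the ylide, loss of iodine or eroded Z-selectivity.
 - Fallback: it sets out from 13 and comes back at 22.
 - Ramirez olefination (CBr4, PPh3, CH2Cl2, 0 °C) gives the 1,1-dibromoalkene F5.
 - Trans-selective Negishi methylation (MeZnBr, PdCl2(DPEphos), THF, 0 °C to rt) replaces only the bromide trans to the quaternary carbon and gives the Z-bromoalkene F6.
 - F6 is coupled with 21 (Pd(PtBu3)2, THF, rt) to give 22.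

3. Step 7.
 - What may go wrong: the acid may ionise the allylic C-O bond (racemisation, allylic transposition, dehydration), or the reaction may stop at the acetal stage.
 - Fallback: it sets out from 6 and comes back at 12, under basic conditions.
 - O-sulfonylation of the enol form (TsCl, Et3N, DMAP, CH2Cl2, 0 °C) gives the E-enol tosylate F7.
 - Addition-elimination of the sodium alkoxide of 11 (NaH, THF, 0 °C) at the vinylogous acceptor gives 12 with the carbinol C-O bond untouched.

**Further compounds**
F1 | step 14 | 2-[(2Z,4S,5S)-2-iodo-4,5-dimethyl-6-oxohept-2-en-4-yl]-6-methoxy-3,5-dimethyl-4H-pyran-4-one | COc1oc([C@@](/C=C(/C)I)(C)[C@H](C)C(C)=O)c(C)c(=O)c1C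
F2 | step 14 | (2Z)-2-methyl-3-(tributylstannyl)prop-2-en-1-ol | CCCC[Sn](CCCC)(CCCC)/C=C(/C)CO
F3 | step 14 | (3S,4R,5Z,7Z)-9-hydroxy-4-(6-methoxy-3,5-dimethyl-4-oxo-4H-pyran-2-yl)-3,4,6,8-tetramethylnona-5,7-dien-2-one | COc1oc([C@@](/C=C(/C)\C=C(\C)CO)(C)[C@H](C)C(C)=O)c(C)c(=O)c1C
F4 | step 14 | (2Z,4Z,6R,7S)-6-(6-methoxy-3,5-dimethyl-4-oxo-4H-pyran-2-yl)-2,4,6,7-tetramethyl-8-oxonona-2,4-dienal | COc1oc([C@@](/C=C(/C)\C=C(\C)C=O)(C)[C@H](C)C(C)=O)c(C)c(=O)c1C
F5 | step 9 | 2-[(3S,4R,5E)-1,1-dibromo-3,4,5-trimethylundeca-1,5,10-trien-3-yl]-6-methoxy-3,5-dimethyl-4H-pyran-4-one | COc1oc([C@@](C=C(Br)Br)(C)[C@H](C)/C(C)=C/CCCC=C)c(C)c(=O)c1C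
F6 | step 9 | 2-[(2Z,4S,5R,6E)-2-bromo-4,5,6-trimethyldodeca-2,6,11-trien-4-yl]-6-methoxy-3,5-dimethyl-4H-pyran-4-one | COc1oc([C@@](/C=C(/C)Br)(C)[C@H](C)/C(C)=C/CCCC=C)c(C)c(=O)c1C
F7 | step 7 | (1E)-2-(6-methoxy-3,5-dimethyl-4-oxo-4H-pyran-2-yl)prop-1-en-1-yl 4-methylbenzenesulfonate | COc1oc(/C(C)=C/OS(=O)(=O)c2ccc(C)cc2)c(C)c(=O)c1C
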